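The ratio that matters is target made per starting material leaked away, and two earlier runs let me read it.

| flask | starting material | reagent | temperature | remark | time |
|---|---|---|---|---|---|
| gamma | 0.0043 M | 10 mM | −5 °C | run made earlier |  |
| theta | 0.028 M | 10 mM | 8 °C | run made earlier |  |
| zeta | 0.010 M | 9.8 mM | −5 °C | run made earlier |  |
| Sunday's | 0.0060 M | 10.0 mM | 0 °C |  | 5.0 min |
| Saturday's | 0.040 M | 6.00 mM | 15 °C |  | 5.0 min |
| Thursday's | 0.0050 M | 5.00 mM | 15 °C |  | 5.0 min |
| Tuesday's | 0.010 M | 10.0 mM | 0 °C |  | 5.0 min |
| Monday's | 0.010 M | 15.0 mM | 0 °C |  | 5.0 min |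

- gamma (time / min: target / %, starting material / %): 0.250: 77.4, 7.9; 0.500: 84.2, 0.8; 1.00: 84.9, 0.1; 2.00: 85.1, 0.2; 4.00: 84.9, 0
- theta (time / min: target / %, starting material / %): 0.333: 34.2, 0.1; 0.833: 35.0, 0; 1.50: 34.6, 0.1; 2.50: 34.6, 0; 4.00: 34.7, 0
- zeta (time / min: target / %, starting material / %): 0.667: 79.0, 0.6; 1.33: 79.0, 0; 2.00: 79.1, 0.5; 3.00: 79.0, 0; 4.00: 79.1, 0

(each reading ± 0.3 percentage points)

- the flasks put in order of amount of target, in percent of the starting material charged, best first, at 5.0 min (Sunday's / Saturday's / Thursday's / Tuesday's / Monday's)
- the amount of target, in percent of the starting material charged of the flask you put first, at 5.0 min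
- the amount of target, in percent of the starting material charged of the flask you put last, at 5.0 min

- the numbers in the tables scatter by 0.3 percentage points (one standard deviation)
- a reading or a percentage of target counts all its forms, free or not
- a reading of starting material is of its free form alone

Gamma's starting material reads 0.1 % at 1.00 min and its target stays flat, so I treat each flask as a finished competition. Target needs reagent; the leak, which I take to use none, doesn't. I call a the reagent concentration at which the two run equally fast. Reagent falls by about c(starting material) during a run, so its mean is the charge minus half of that. I fold this into a leak number, a selectivity factor: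

N = a / (c(reagent) − c(starting material)/2)

target share = 1 / (1 + N)

Run backwards, gamma gives a = 1.40 mM and zeta 1.27 mM. These are different charges at −5 °C, so their closeness tests the form. I carry their mean, the leak constant a = 1.33 mM.

One number isn't enough, though. Theta's mean reagent comes out at −4.00 mM, which has no meaning: there reagent is the limiting reagent, and the cap c(reagent)/c(starting material) = 35.7 % stands just above the reading of 34.7 %. So the shortcut fails in theta, and there I use the uncut balance, c(starting material) = c(target) + a·ln(c(reagent)/(c(reagent) − c(target))), with c(target) the amount made. It gives a rough 5.13 mM at 8 °C, rough because the reading lies so near its cap, and that is larger than the 1.33 mM read at −5 °C.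

At a's value, N is 0.133 for Monday's, 0.190 for Sunday's, 0.266 for Tuesday's and 0.533 for Thursday's. That gives Monday's 88.2 %, which I hold as high, because a was read at −5 °C and Monday's stands at 0 °C, where I expect it between that 1.33 mM and theta's larger 5.13 mM. Saturday's mean reagent is −14.0 mM, so I put it just under its cap of 15.0 %.

The forecast says Monday's > Sunday's > Tuesday's > Thursday's > Saturday's, with 82 % (78 % to 86 %) and 14.5 % (13.5 % to 15 %), holding that “yields are set by competition, not by time”.

The flask gives Monday's > Sunday's > Tuesday's > Thursday's > Saturday's, with 84.6 % for Monday's and 14.6 % for Saturday's.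

    starting material ⇌ tautomer (K = 1.80, k = 0.340 s⁻¹, Ea = 72.0 kJ mol⁻¹, ΔH = −29.0 kJ mol⁻¹)
    starting material + reagent → isomer of the product (k = 1.50 M⁻¹ s⁻¹, Ea = 44.0 kJ mol⁻¹)
    reagent + tautomer → target (k = 410 M⁻¹ s⁻¹, Ea = 44.0 kJ mol⁻¹)
    tautomer → side product (k = 0.510 s⁻¹, Ea = 71.0 kJ mol⁻¹)
    crystals ⇌ target, rate k5*(cs5 - [target]) while solid is left; crystals form when [target] > cs5 (solubility = 0.270 mM, k = 1.50 s⁻¹)
    starting material + target ⇌ idle adduct, settled at all times (K = 310 M⁻¹, ΔH = −10.0 kJ mol⁻¹)
    (constants at 0 °C)

Monday's ends with 10.7 % side product and 4.65 % isomer of the product beside its target, 3.6 percentage points below my share. With a at 1.33 mM, Tuesday's N of 0.266 gives 79.0 %, and Tuesday's flask holds 77.6 % target.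

All runs were computed from invented constants, noise included.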